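| flask | starting material | free enzyme | temperature | remark | time |
|---|---|---|---|---|---|
| alder | 0.20 M | 0.83 µM | −10 °C | run made earlier |  |
| maple | 0.20 M | 2.3 µM | 1 °C | run made earlier |  |
| eta | 0.20 M | 3.0 µM | 5 °C |  | 40 h |
| zeta | 0.20 M | 1.0 µM | 5 °C |  | 40 h |
| gamma | 0.20 M | 1.0 µM | −15 °C |  | 40 h |
| alpha | 0.20 M | 3.0 µM | −15 °C |  | 40 h |

- alder (time / h: target / %): 15.0: 10; 30.0: 22; 48.0: 28; 60.0: 35; 96.0: 42
- maple (time / h: target / %): 8.00: 29; 15.0: 38; 25.0: 51; 30.0: 52; 40.0: 51

(each reading ± 1.5 percentage points)

- amounts and yields of target count idle complex too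
- the numbers in the tables scatter by 1.5 percentage points (one standard deviation)
- steps that have been proposed: free enzyme -> unfolded enzyme; starting material + free enzyme -> target + free enzyme; target <-> isomer of the product; free enzyme + target <-> idle complex

* all flasks from highest to lowest amount of target, in percent of the starting material charged, at 40 h (eta / zeta / gamma / alpha)
* the amount of target, in percent of the starting material charged of the flask you put first, at 40 h
* the amount of target, in percent of the starting material charged of the flask you put last, at 40 h

1. Zeta holds 2.00 × 10⁵ molecules of starting material per free enzyme, and the enzyme comes back after each turn. So take c(free enzyme) as its charge. Then c(starting material) decays pseudo-first-order, falling by a factor e in a filling time that varies inversely with the charge.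

2. Read that time early in each run. Alder at 30.0 h gives 121 h, and maple at 8.00 h gives 23.4 h. Per unit of charge, maple fills 1.87 times as fast; I take the logarithm of that speed as linear in temperature.

3. The filling time of gamma is then 133 h, and of alpha 44.4 h. For zeta it is 42.8 h, and for eta 14.3 h.

4. The second time is a loss time of target. Maple stands flat near 52% at 30.0 h. Target readings cannot separate lost target from stopped enzyme, so I assume loss: making equals losing there, which gives 43.9 h. Alder at 60.0 h reads 35% against 39.1% from filling alone, and at 96.0 h it reads 42% against 54.8%, so the gap in alder grows, and I take filling alone at −15 °C as a high estimate.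

5. My reckoning from the two times, making then losing, gives eta 50.6% and zeta 37.1%. Filling alone gives alpha 59.4% and gamma 26.0%. My order is alpha, eta, zeta, gamma.

6. The forecast says alpha > eta > gamma > zeta, with 60% and 21.5%, holding that “Colder wins at equal enzyme loading”.

7. The flasks give alpha > eta > zeta > gamma, with 54.0% first and 23.8% last.

    free enzyme → unfolded enzyme (k = 0.00190 h⁻¹, Ea = 204 kJ mol⁻¹)
    starting material + free enzyme → target + free enzyme, rate k2*[starting material]*[free enzyme]/(1 + ([starting material]/Km2)) (0.300 M, k = 42000 L mol⁻¹ h⁻¹, Ea = 37.0 kJ mol⁻¹)
    target ⇌ isomer of the product (K = 1.90, k = 0.0390 h⁻¹, Ea = 89.0 kJ mol⁻¹, ΔH = −55.0 kJ mol⁻¹)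
    free enzyme + target ⇌ idle complex (K = 3.30 L mol⁻¹, k = 4.00 L mol⁻¹ h⁻¹, Ea = 74.0 kJ mol⁻¹, ΔH = −24.0 kJ mol⁻¹)
    (constants at 5 °C)

In alpha the forward turning of target into isomer of the product has a half-life of 15 d, longer than the 40 h of the run. Gamma has 75% of its starting material left at 40 h, so 25.0% has reacted, against 26.0% from its filling time. Charge gamma with 1.70 µM of free enzyme instead: the filling time becomes 78.3 h, which gives 40.0% reacted. That neighbour keeps 62% of its starting material and holds 36.5% target.

The earlier runs and the new flask were computed from invented constants; noise was put on by code.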